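**Plan**
1. Cuts: the side-arm methyl ester and its ortho phenol are folded back into a dihydrocoumarin lactone, and the C7 hydroxyl into an acetate. Then O1–C8a of the coumarin is cut, then C3=C4, then the ArO–CH2 bond. This leads to 7-hydroxychroman-2-one, tert-butyl bromoacetate and vanillin.
2. Enabling feature: in the benzo ring of the coumarin, C8a (bearing O1) is para to C6–OMe and C4a is para to C7–OH. Deleting O1 therefore leaves the vanillin substitution pattern, with C8a as the open, methoxy-activated ortho C–H of a cinnamic acid.
3. Forward order: the saturated lactone ring is bought ready-made and masks one phenol plus the acid. The chain is joined by O-alkylation and Perkin condensation (C3=C4). The pyranone ring closes last by photocatalytic C–H lactonisation, and methanolysis then opens only the saturated lactone.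
4. Stereochemistry: the target has no stereocentre. The only stereo-element on the way is the (Z)-alkene from the Perkin step, and it is inverted photochemically inside the key step.

Key step: step 4

Assumption: 7-hydroxychroman-2-one, tert-butyl bromoacetate and vanillin are taken as catalogue compounds; the target is achiral, so no configuration has to be chosen.

**Step 1**
Reactants: 1 7-hydroxychroman-2-one; 2 tert-butyl bromoacetate
Product: 3 tert-butyl 2-[(2-oxochroman-7-yl)oxy]acetate
Conditions: K2CO3 (dried), acetone, rt
Reagents that add atoms: none
Why: Williamson ether synthesis: anhydrous carbonate deprotonates the single free phenol, whose SN2 attack on the activated α-bromo ester is fast at room temperature, so the aryl-ester lactone that hides the second phenol and the propanoic acid should stay closed.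

**Step 2**
Reactants: 3 tert-butyl 2-[(2-oxochroman-7-yl)oxy]acetate
Product: 4 2-[(2-oxochroman-7-yl)oxy]acetic acid
Conditions: TFA/CH2Cl2 (1:2), 0 °C to rt
Reagents that add atoms: none
Why: Acidolysis of a tert-butyl ester (protonation, loss of the tert-butyl cation as 2-methylpropene) needs neither base nor nucleophile, so the lactone and the aryl alkyl ether are untouched.

**Step 3**
Reactants: 4 2-[(2-oxochroman-7-yl)oxy]acetic acid; 5 vanillin
Product: 8 (Z)-3-(4-acetoxy-3-methoxyphenyl)-2-[(2-oxochroman-7-yl)oxy]acrylic acid, via vanillin acetate 6 (not isolated), via acetic mixed anhydride 7 (not isolated)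
Conditions: Ac2O (4 equiv), Et3N (2 equiv), toluene, 100 °C; then H2O, rt
Reagents that add atoms: acetic anhydride CC(=O)OC(C)=O
Why: Perkin condensation in its Oglialoro form (an aryloxyacetic acid as the enol component): the phenol of 5 is acetylated at once to 6, acid 4 is activated as mixed anhydride 7 whose α-CH2 is the most acidic one present, its amine-generated enolate adds to the aldehyde, and acyl transfer followed by loss of acetate gives the alkene with the β-aryl and carboxyl groups trans, which is the (Z)-descriptor here because the aryloxy group outranks carboxyl.

**Step 4**
Reactants: 8 (Z)-3-(4-acetoxy-3-methoxyphenyl)-2-[(2-oxochroman-7-yl)oxy]acrylic acid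
Product: 10 6-methoxy-2-oxo-3-[(2-oxochroman-7-yl)oxy]-2H-chromen-7-yl acetate, via (E)-acid isomer 9 (not isolated)
Conditions: riboflavin tetraacetate (5 mol %), O2 (1 atm), MeCN (dilute), 402 nm LEDs, rt
Reagents that add atoms: none
Why: Triplet energy transfer from the excited flavin to the styrene chromophore of 8 gives a twisted triplet that relaxes to both alkene geometries, so isomer 9, in which the carboxyl group faces the arene, is supplied continuously. A second excited flavin then removes one electron from 9 (from the anisole-type π system or its carboxylate), the carboxyl oxygen bonds to the ortho carbon to form O1–C8a, and loss of a proton and of a hydrogen atom to the flavin semiquinone restores aromaticity, after which O2 reoxidises the dihydroflavin and ends as H2O2. The closest known reaction type is the flavin-photocatalysed isomerisation and oxidative cyclisation cascade of cinnamic acids to coumarins, a relative of the photoredox dehydrogenative lactonisation of 2-arylbenzoic acids. The pyranone closes in a 6-endo-trig mode on the C1–C6 bond of the arene (C1 carries the side chain, C3 the methoxyl); the competing 5-exo ipso attack would give a spiro-dienyl radical that cannot rearomatise and should revert. No stereocentre is formed, and the geometry of 8 does not matter because only 9 can cyclise and its irreversible consumption drains the photostationary mixture. The step needs site selectivity between the two ortho C–H bonds and chemoselectivity between the two arenes: C6 is para to the methoxyl (highest spin and charge density in the radical cation) and sterically open whereas C2 is squeezed between side chain and methoxyl, the acetate blocks phenoxyl chemistry at the C4 oxygen, and the chromanone arene, acylated on one oxygen and tied to an electron-poor vinyl carbon through the other, is harder to oxidise.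

**Step 5**
Reactants: 10 6-methoxy-2-oxo-3-[(2-oxochroman-7-yl)oxy]-2H-chromen-7-yl acetate
Product: 11 methyl 3-[2-hydroxy-4-[(7-hydroxy-6-methoxy-2-oxo-2H-chromen-3-yl)oxy]phenyl]propanoate (CNP0259806.0)
Conditions: HCl (1.25 M in MeOH), rt to 40 °C
Reagents that add atoms: methanol CO
Why: Acid-catalysed transesterification: the large excess of methanol drives exchange of both phenol esters (the acetate leaves as methyl acetate, the saturated lactone becomes methyl ester plus phenol), whereas the coumarin lactone is held shut by its cis-locked conjugated ring and the C3 aryl vinyl ether, deactivated by the adjacent carbonyl, is not protonated; the acid is neutralised before evaporation so that the product cannot re-lactonise.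

**Compound list**
1 | 7-hydroxychroman-2-one | O=C1CCc2ccc(O)cc2O1 | starting material
2 | tert-butyl bromoacetate | CC(C)(C)OC(=O)CBr | starting material
3 | tert-butyl 2-[(2-oxochroman-7-yl)oxy]acetate | CC(C)(C)OC(=O)COc1ccc2CCC(=O)Oc2c1 | intermediate
4 | 2-[(2-oxochroman-7-yl)oxy]acetic acid | OC(=O)COc1ccc2CCC(=O)Oc2c1 | intermediate
5 | vanillin | COc1cc(C=O)ccc1O | starting material
6 | vanillin acetate (4-formyl-2-methoxyphenyl acetate) | COc1cc(C=O)ccc1OC(C)=O | intermediate (not isolated)
7 | acetic 2-[(2-oxochroman-7-yl)oxy]acetic anhydride | CC(=O)OC(=O)COc1ccc2CCC(=O)Oc2c1 | intermediate (not isolated)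
8 | (Z)-3-(4-acetoxy-3-methoxyphenyl)-2-[(2-oxochroman-7-yl)oxy]acrylic acid | CC(=O)Oc1ccc(/C=C(\Oc2ccc3CCC(=O)Oc3c2)C(=O)O)cc1OC | intermediate
9 | (E)-3-(4-acetoxy-3-methoxyphenyl)-2-[(2-oxochroman-7-yl)oxy]acrylic acid | CC(=O)Oc1ccc(/C=C(/Oc2ccc3CCC(=O)Oc3c2)C(=O)O)cc1OC | intermediate (not isolated)
10 | 6-methoxy-2-oxo-3-[(2-oxochroman-7-yl)oxy]-2H-chromen-7-yl acetate | CC(=O)Oc1cc2oc(=O)c(Oc3ccc4CCC(=O)Oc4c3)cc2cc1OC | intermediate
11 | methyl 3-[2-hydroxy-4-[(7-hydroxy-6-methoxy-2-oxo-2H-chromen-3-yl)oxy]phenyl]propanoate | COC(=O)CCc1ccc(Oc2cc3cc(OC)c(O)cc3oc2=O)cc1O | target

**Step count**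
Total steps: 5. Longest linear sequence: 5 (1 → 3 → 4 → 8 → 10 → 11); vanillin enters at step 3.

**Steps most likely to fail**

Step 4 is the riskiest.
- The aryloxy-substituted alkene is an enol ether and flavins also sensitise singlet oxygen, so oxidative cleavage of the C3=C4 bond may outrun cyclisation.
- Further loss channels are decarboxylation after carboxylate oxidation, benzylic oxidation at the chromanone CH2 para to the ether oxygen, and stalling at the photostationary mixture.

The fallback sets out from 4 and returns at 10, and it brings the ring oxygen in with the aldehyde. Selective AlCl3 demethylation of commercial 2,4,5-trimethoxybenzaldehyde (CH2Cl2, rt) cleaves the methoxyls ortho and para to the formyl group and should give 2,4-dihydroxy-5-methoxybenzaldehyde F1. Perkin–Oglialoro condensation of this aldehyde with acid 4 (Ac2O, Et3N, 100 °C) forms C3=C4, lactonises through the ortho phenol and acetylates the C7 phenol in one pot. That delivers 10 without passing through 8.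

Step 3 comes second.
- At 100 °C in Ac2O/Et3N the saturated lactone may be opened by acetolysis.
- Its own α-CH2 may enolise and condense with the aldehyde.
- Acetic anhydride itself may compete as the enol component.

The fallback sets out from 1 and returns at 8. It replaces the hot condensation by a room-temperature olefination.
- Regitz diazo transfer (4-acetamidobenzenesulfonyl azide, DBU, MeCN) onto commercial tert-butyl diethylphosphonoacetate gives tert-butyl 2-diazo-2-(diethoxyphosphoryl)acetate F2.
- Rh2(OAc)4-catalysed carbenoid O–H insertion into phenol 1 (toluene, 80 °C) gives racemic tert-butyl 2-(diethoxyphosphoryl)-2-[(2-oxochroman-7-yl)oxy]acetate F3.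
- Horner–Wadsworth–Emmons olefination under Masamune–Roush conditions (LiCl, DBU, MeCN, rt) uses vanillin acetate 6, here employed as an isolated or purchased reagent. It gives tert-butyl (Z)-3-(4-acetoxy-3-methoxyphenyl)-2-[(2-oxochroman-7-yl)oxy]acrylate F4, whose alkene geometry is of no consequence.
- TFA/CH2Cl2 then frees acid 8. Any of its isomer 9 that accompanies it serves step 4 equally well.

Step 1 comes third.
- The phenoxide of 1 may attack the aryl-ester lactone of a second molecule, causing transesterification and oligomerisation.
- Adventitious water may hydrolyse the lactone.
- Either process uncovers the second phenol and destroys the differentiation of the two ring oxygens.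

The fallback sets out from 1 and returns at 3. It is a Mitsunobu etherification of 1 with commercial tert-butyl glycolate (PPh3, DIAD, THF, 0 °C to rt). This activates the alcohol partner under essentially neutral conditions, so no carbonate base and no standing concentration of phenoxide are present. New compounds on this detour: none F0.

**Further compounds**
F1 | step 4 | 2,4-dihydroxy-5-methoxybenzaldehyde | COc1cc(C=O)c(O)cc1O
F2 | step 3 | tert-butyl 2-diazo-2-(diethoxyphosphoryl)acetate | CCOP(=O)(OCC)C(=[N+]=[N-])C(=O)OC(C)(C)C
F3 | step 3 | tert-butyl 2-(diethoxyphosphoryl)-2-[(2-oxochroman-7-yl)oxy]acetate (racemic) | CCOP(=O)(OCC)C(Oc1ccc2CCC(=O)Oc2c1)C(=O)OC(C)(C)C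
F4 | step 3 | tert-butyl (Z)-3-(4-acetoxy-3-methoxyphenyl)-2-[(2-oxochroman-7-yl)oxy]acrylate | CC(=O)Oc1ccc(/C=C(\Oc2ccc3CCC(=O)Oc3c2)C(=O)OC(C)(C)C)cc1OC
F0 | step 1 | none | none
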